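**Plan**
1. The target is (13E)-2β-acetoxylabda-8(17),13-dien-15-oic acid; labdane numbering is used throughout and β is the face of the C10 methyl group.
2. Retrosynthetic cuts, in order: the C15 allyl ester and the axial C2 acetate (from a 2α-silyl ether by oxidation–reduction); C8=C17 (methylenation of a ring B ketone); C13=C14 (Horner–Wadsworth–Emmons); C9–C11 (Michael addition, with loss of a C9 carboxyl); C9–C10 (cation–olefin closure of ring B); C8–C9 and C5–C6 (Claisen condensation, Negishi coupling).
3. Forward: ring A is bought as (4R,6R)-actinol, a keto ester chain is attached at C5, ring B closes onto C10, the side chain is joined at C9 as a 3-oxobutyl group and finished by two olefinations.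
4. Enabling feature: the C8 carbonyl of ring B, with a temporary allyl carboxylate on C9, makes C9 the only nucleophilic carbon although it is neopentyl to the quaternary C10; the carboxyl then leaves as CO2 and C8=O becomes the C8=C17 methylene.
5. Stereochemistry: the C2 silyloxy group from actinol fixes the ring A conformation and hence the face of C5 protonation (C5, C10, trans fusion); C9 is set by α-face protonation after decarboxylation (also the stable epimer); C13=C14 E comes from the phosphonate olefination; C2 is inverted to the axial 2β-acetate by hydride attack on the 2-ketone from the open α face.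

Key step: step 6

Assumption: (4R,6R)-actinol (1) is taken as a purchasable chiral building block; it is otherwise available from ketoisophorone by the established two-stage reduction.

**Step 1**
Reactants: 1 (4R,6R)-4-hydroxy-2,2,6-trimethylcyclohexan-1-one
Product: 2 (4R,6R)-4-[(tert-butyldiphenylsilyl)oxy]-2,2,6-trimethylcyclohexan-1-one
Conditions: TBDPSCl, imidazole, DMF, rt
Reagents that add atoms: tert-butyl(chloro)diphenylsilane, CC(C)(C)[Si](Cl)(c1ccccc1)c1ccccc1
Why: Silyl ether protection of the unhindered equatorial secondary alcohol; the acid-stable TBDPS group is chosen to survive SnCl4 in step 5 and the bases of steps 2, 4 and 8.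

**Step 2**
Reactants: 2 (4R,6R)-4-[(tert-butyldiphenylsilyl)oxy]-2,2,6-trimethylcyclohexan-1-one
Product: 4 (4R)-4-[(tert-butyldiphenylsilyl)oxy]-2,6,6-trimethylcyclohex-1-en-1-yl trifluoromethanesulfonate, via lithium enolate 3 (not isolated)
Conditions: LiN(i-Pr)2, THF, −78 to 0 °C; then PhNTf2, −78 °C to rt
Reagents that add atoms: N-phenylbis(trifluoromethanesulfonimide), O=S(=O)(N(c1ccccc1)S(=O)(=O)C(F)(F)F)C(F)(F)F; lithium diisopropylamide, [Li+].CC(C)[N-]C(C)C
Why: Enol triflate formation is regiospecific because only C10 carries an α-hydrogen (C4 is quaternary); the C10 stereocentre of 2 is deliberately erased and the C2 centre is untouched.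

**Step 3**
Reactants: 4 (4R)-4-[(tert-butyldiphenylsilyl)oxy]-2,6,6-trimethylcyclohex-1-en-1-yl trifluoromethanesulfonate; 5 (3-ethoxy-3-oxopropyl)zinc bromide
Product: 6 ethyl 3-[(4R)-4-[(tert-butyldiphenylsilyl)oxy]-2,6,6-trimethylcyclohex-1-en-1-yl]propanoate
Conditions: Pd(PPh3)4 (5 mol %), LiCl, THF–NMP, 60 °C
Reagents that add atoms: none
Why: Negishi coupling of a vinyl triflate with a zinc homoenolate should form the C5–C6 bond with the tetrasubstituted C5=C10 alkene kept in place.

**Step 4**
Reactants: 6 ethyl 3-[(4R)-4-[(tert-butyldiphenylsilyl)oxy]-2,6,6-trimethylcyclohex-1-en-1-yl]propanoate; 7 allyl acetate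
Product: 8 allyl 5-[(4R)-4-[(tert-butyldiphenylsilyl)oxy]-2,6,6-trimethylcyclohex-1-en-1-yl]-3-oxopentanoate
Conditions: LiN(i-Pr)2 (3 equiv), 7 (3 equiv), THF, −78 °C; then 6, −78 to 0 °C; aqueous NH4Cl
Reagents that add atoms: none
Why: Crossed Claisen condensation of the ethyl ester with excess lithium enolate of allyl acetate should give the β-keto ester (C8 ketone, C9 methylene), driven by deprotonation of the product.

**Step 5**
Reactants: 8 allyl 5-[(4R)-4-[(tert-butyldiphenylsilyl)oxy]-2,6,6-trimethylcyclohex-1-en-1-yl]-3-oxopentanoate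
Product: 10 allyl 2α-[(tert-butyldiphenylsilyl)oxy]-4,4,10-trimethyl-8-oxo-trans-decalin-9β-carboxylate, via tertiary C10 carbocation 9 (not isolated)
Conditions: SnCl4 (1.5 equiv), CH2Cl2 (not dried), 0 °C to rt
Reagents that add atoms: none
Why: SnCl4-mediated cation–olefin cyclisation of an unsaturated β-keto ester (the reaction type used for dihydro-β-ionone-derived keto esters) should protonate C5 and let the tin-chelated enol attack the C10 cation through C9 (the chelate blocks O-attack); the equatorial 2α-silyloxy group fixes the ring A half-chair so that the pseudoaxial C4 methyl shields the β face and the proton enters C5 from the α face, after which chair–chair closure with the C5 chain equatorial gives the trans fusion (5α-H, 10β-methyl) and an equatorial C9 ester.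

**Step 6**
Reactants: 10 allyl 2α-[(tert-butyldiphenylsilyl)oxy]-4,4,10-trimethyl-8-oxo-trans-decalin-9β-carboxylate; 11 but-3-en-2-one
Product: 12 allyl 2α-[(tert-butyldiphenylsilyl)oxy]-4,4,10-trimethyl-8-oxo-9α-(3-oxobutyl)-trans-decalin-9β-carboxylate
Conditions: Cs2CO3 (0.2 equiv), MeCN, 0 °C to rt
Reagents that add atoms: none
Why: Catalytic carbonate deprotonates 10 only at C9, the one carbon flanked by both the C8 ketone and the ester carbonyl, and the stabilised enolate adds 1,4 to butenone, whose terminal carbon becomes C11 and whose enolate is reprotonated by the next molecule of 10. The closest known reaction type is the Michael addition of cyclic 2-alkoxycarbonyl ketones to vinyl ketones (the first stage of a Robinson annulation), together with the C9 alkylation of this ring system by allylic and benzylic halides. No ring is closed in this step. The new quaternary C9 should form by approach of the acceptor to the α face, anti to the axial C10 methyl group, but this centre is provisional and is rewritten when the carboxyl is removed in step 7. The step needs C- over O-alkylation and C9 over C7 regioselectivity, secured by the soft reversible acceptor and by the fact that only the C9 hydrogen is acidic enough for the weak base. It also needs the adduct not to close by aldol reaction, which the catalytic weak base, the low temperature and the hindered C8 carbonyl should ensure.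

**Step 7**
Reactants: 12 allyl 2α-[(tert-butyldiphenylsilyl)oxy]-4,4,10-trimethyl-8-oxo-9α-(3-oxobutyl)-trans-decalin-9β-carboxylate
Product: 14 2α-[(tert-butyldiphenylsilyl)oxy]-14,15,17-trinorlabdane-8,13-dione, via β-keto acid 13 (not isolated)
Conditions: Pd(OAc)2 (5 mol %), PPh3 (20 mol %), HCO2H, Et3N, THF, rt to 40 °C
Reagents that add atoms: none
Why: Tsuji deallylation–decarboxylation of an allyl β-keto ester (zerovalent palladium formed in the flask, formate reducing the π-allyl complex) is neutral enough to spare the 1,5-diketone from aldol closure, and the C8 enol should be protonated at C9 from the α face, anti to the C10 methyl, giving 9α-H with the side chain equatorial (9β), which is also the thermodynamic epimer.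

**Step 8**
Reactants: 14 2α-[(tert-butyldiphenylsilyl)oxy]-14,15,17-trinorlabdane-8,13-dione; 15 allyl 2-(diethoxyphosphoryl)acetate
Product: 16 allyl (13E)-2α-[(tert-butyldiphenylsilyl)oxy]-8-oxo-17-norlabd-13-en-15-oate
Conditions: NaH (1.3 equiv), 15 (1.5 equiv), THF, 0 °C; then 14, rt to 50 °C
Reagents that add atoms: none
Why: Horner–Wadsworth–Emmons olefination should take place at the unhindered C13 methyl ketone and not at the α-branched C8 ketone, and the stabilised phosphonate should favour the E alkene (chain trans to the ester); the minor Z isomer would be removed by chromatography.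

**Step 9**
Reactants: 16 allyl (13E)-2α-[(tert-butyldiphenylsilyl)oxy]-8-oxo-17-norlabd-13-en-15-oate
Product: 17 allyl (13E)-2α-[(tert-butyldiphenylsilyl)oxy]labda-8(17),13-dien-15-oate
Conditions: Zn, CH2Br2, TiCl4, THF, 0 °C; then 16, CH2Cl2, rt
Reagents that add atoms: dibromomethane, BrCBr
Why: Takai–Lombardo methylenation is non-basic and selective for ketones over esters, so the hindered enolisable C8 ketone should become the C8=C17 methylene without epimerising C9 or deconjugating the enoate.

**Step 10**
Reactants: 17 allyl (13E)-2α-[(tert-butyldiphenylsilyl)oxy]labda-8(17),13-dien-15-oate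
Product: 18 allyl (13E)-2α-hydroxylabda-8(17),13-dien-15-oate
Conditions: TBAF, AcOH, THF, rt
Reagents that add atoms: none
Why: Fluoride desilylation, buffered with acetic acid, should free the C2 alcohol without touching the allyl ester or the exocyclic alkene.

**Step 11**
Reactants: 18 allyl (13E)-2α-hydroxylabda-8(17),13-dien-15-oate
Product: 19 allyl (13E)-2-oxolabda-8(17),13-dien-15-oate
Conditions: Dess–Martin periodinane, CH2Cl2, 0 °C to rt
Reagents that add atoms: none
Why: Dess–Martin oxidation of the secondary alcohol is mild enough for both alkenes and leaves the C2 ketone as the only ketone in the molecule.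

**Step 12**
Reactants: 19 allyl (13E)-2-oxolabda-8(17),13-dien-15-oate
Product: 20 allyl (13E)-2β-hydroxylabda-8(17),13-dien-15-oate
Conditions: NaBH4, MeOH–THF, −20 °C
Reagents that add atoms: none
Why: Borohydride reduction of a ketone whose β face is blocked by the two syn-axial methyl groups (on C10 and C4) should deliver hydride from the α face and give the axial 2β-alcohol, as with other ketones flanked by two axial methyl groups; the conjugated ester is not reduced.

**Step 13**
Reactants: 20 allyl (13E)-2β-hydroxylabda-8(17),13-dien-15-oate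
Product: 21 allyl (13E)-2β-acetoxylabda-8(17),13-dien-15-oate
Conditions: Ac2O, DMAP, Et3N, CH2Cl2, rt to 40 °C
Reagents that add atoms: acetic anhydride, CC(=O)OC(C)=O
Why: DMAP-catalysed acetylation is the standard acylation for hindered axial alcohols and proceeds with retention at C2.

**Step 14**
Reactants: 21 allyl (13E)-2β-acetoxylabda-8(17),13-dien-15-oate
Product: 22 (13E)-2β-acetoxylabda-8(17),13-dien-15-oic acid
Conditions: Pd(PPh3)4 (5 mol %), morpholine, THF, rt
Reagents that add atoms: none
Why: Tsuji–Trost deallylation with an amine allyl acceptor should release the carboxylic acid under neutral conditions that leave the acetate, the exocyclic alkene and the E enoate intact.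

**Compound list**
1 | (4R,6R)-4-hydroxy-2,2,6-trimethylcyclohexan-1-one (actinol) | O=C1C(C)(C)C[C@H](O)C[C@H]1C | starting material
2 | (4R,6R)-4-[(tert-butyldiphenylsilyl)oxy]-2,2,6-trimethylcyclohexan-1-one | O=C1C(C)(C)C[C@H](O[Si](c2ccccc2)(c2ccccc2)C(C)(C)C)C[C@H]1C | intermediate
3 | lithium (4R)-4-[(tert-butyldiphenylsilyl)oxy]-2,6,6-trimethylcyclohex-1-en-1-olate (lithium enolate of 2) | CC1=C([O-])C(C)(C)C[C@H](O[Si](c2ccccc2)(c2ccccc2)C(C)(C)C)C1.[Li+] | intermediate
4 | (4R)-4-[(tert-butyldiphenylsilyl)oxy]-2,6,6-trimethylcyclohex-1-en-1-yl trifluoromethanesulfonate | CC1=C(OS(=O)(=O)C(F)(F)F)C(C)(C)C[C@H](O[Si](c2ccccc2)(c2ccccc2)C(C)(C)C)C1 | intermediate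
5 | (3-ethoxy-3-oxopropyl)zinc bromide | CCOC(=O)CC[Zn]Br | starting material
6 | ethyl 3-[(4R)-4-[(tert-butyldiphenylsilyl)oxy]-2,6,6-trimethylcyclohex-1-en-1-yl]propanoate | CC1=C(CCC(=O)OCC)C(C)(C)C[C@H](O[Si](c2ccccc2)(c2ccccc2)C(C)(C)C)C1 | intermediate
7 | allyl acetate (prop-2-en-1-yl acetate) | CC(=O)OCC=C | starting material
8 | allyl 5-[(4R)-4-[(tert-butyldiphenylsilyl)oxy]-2,6,6-trimethylcyclohex-1-en-1-yl]-3-oxopentanoate | CC1=C(CCC(=O)CC(=O)OCC=C)C(C)(C)C[C@H](O[Si](c2ccccc2)(c2ccccc2)C(C)(C)C)C1 | intermediate
9 | tertiary C10 carbocation formed from 8 by protonation of C5 on the α face | C[C+]1[C@@H](CCC(=O)CC(=O)OCC=C)C(C)(C)C[C@H](O[Si](c2ccccc2)(c2ccccc2)C(C)(C)C)C1 | intermediate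
10 | allyl 2α-[(tert-butyldiphenylsilyl)oxy]-4,4,10-trimethyl-8-oxo-trans-decalin-9β-carboxylate (5α-H, 9α-H, 10β-methyl) | O=C1CC[C@H]2C(C)(C)C[C@H](O[Si](c3ccccc3)(c3ccccc3)C(C)(C)C)C[C@]2(C)[C@H]1C(=O)OCC=C | intermediate
11 | but-3-en-2-one (methyl vinyl ketone) | CC(=O)C=C | starting material
12 | allyl 2α-[(tert-butyldiphenylsilyl)oxy]-4,4,10-trimethyl-8-oxo-9α-(3-oxobutyl)-trans-decalin-9β-carboxylate | O=C1CC[C@H]2C(C)(C)C[C@H](O[Si](c3ccccc3)(c3ccccc3)C(C)(C)C)C[C@]2(C)[C@@]1(CCC(C)=O)C(=O)OCC=C | intermediate
13 | 2α-[(tert-butyldiphenylsilyl)oxy]-4,4,10-trimethyl-8-oxo-9α-(3-oxobutyl)-trans-decalin-9β-carboxylic acid | O=C1CC[C@H]2C(C)(C)C[C@H](O[Si](c3ccccc3)(c3ccccc3)C(C)(C)C)C[C@]2(C)[C@@]1(CCC(C)=O)C(=O)O | intermediate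
14 | 2α-[(tert-butyldiphenylsilyl)oxy]-14,15,17-trinorlabdane-8,13-dione (9β side chain) | O=C1CC[C@H]2C(C)(C)C[C@H](O[Si](c3ccccc3)(c3ccccc3)C(C)(C)C)C[C@]2(C)[C@H]1CCC(C)=O | intermediate
15 | allyl 2-(diethoxyphosphoryl)acetate | CCOP(=O)(CC(=O)OCC=C)OCC | starting material
16 | allyl (13E)-2α-[(tert-butyldiphenylsilyl)oxy]-8-oxo-17-norlabd-13-en-15-oate | O=C1CC[C@H]2C(C)(C)C[C@H](O[Si](c3ccccc3)(c3ccccc3)C(C)(C)C)C[C@]2(C)[C@H]1CC/C(C)=C/C(=O)OCC=C | intermediate
17 | allyl (13E)-2α-[(tert-butyldiphenylsilyl)oxy]labda-8(17),13-dien-15-oate | C=C1CC[C@H]2C(C)(C)C[C@H](O[Si](c3ccccc3)(c3ccccc3)C(C)(C)C)C[C@]2(C)[C@H]1CC/C(C)=C/C(=O)OCC=C | intermediate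
18 | allyl (13E)-2α-hydroxylabda-8(17),13-dien-15-oate | C=C1CC[C@H]2C(C)(C)C[C@H](O)C[C@]2(C)[C@H]1CC/C(C)=C/C(=O)OCC=C | intermediate
19 | allyl (13E)-2-oxolabda-8(17),13-dien-15-oate | C=C1CC[C@H]2C(C)(C)CC(=O)C[C@]2(C)[C@H]1CC/C(C)=C/C(=O)OCC=C | intermediate
20 | allyl (13E)-2β-hydroxylabda-8(17),13-dien-15-oate | C=C1CC[C@H]2C(C)(C)C[C@@H](O)C[C@]2(C)[C@H]1CC/C(C)=C/C(=O)OCC=C | intermediate
21 | allyl (13E)-2β-acetoxylabda-8(17),13-dien-15-oate | C=C1CC[C@H]2C(C)(C)C[C@@H](OC(C)=O)C[C@]2(C)[C@H]1CC/C(C)=C/C(=O)OCC=C | intermediate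
22 | (13E)-2β-acetoxylabda-8(17),13-dien-15-oic acid | C=C1CC[C@H]2C(C)(C)C[C@@H](OC(C)=O)C[C@]2(C)[C@H]1CC/C(C)=C/C(=O)O | target

Total step count: 14. Longest linear sequence: 14 steps (1 to 22).

**Steps most likely to fail**

Step 5. The relay of chirality from C2 to C5 rests on one ring A conformation, so facial selectivity in the protonation could be poor. The cation could also lose a proton toward C1, making the silyl ether allylic and ionisable, or close to the cis-fused ring system. The fallback sets out from 6 and returns at 10, and fixes C5 before the ring is closed. Hydroboration–oxidation of the C5=C10 alkene (BH3·THF, then NaBO3·4H2O) should add hydrogen to C5 and boron to the less hindered C10 in one irreversible syn step on the α face, giving the C10 tertiary alcohol F1. Crossed Claisen condensation with the lithium enolate of allyl acetate (as in step 4, one further equivalent of base for the hydroxyl) gives the hydroxy keto ester F2. Ionisation of the tertiary alcohol with SnCl4 at −78 °C then forms the C10 cation with the C5 hydrogen already in place, and closure through C9 gives 10.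

Step 6. Addition at C9, which lies next to the quaternary C10, may be slow, so that polymerisation of butenone, reversal of the addition or O-alkylation take over. The fallback sets out from 10 and returns at 12, replacing the conjugate addition with an allylic alkylation. Alkylation of the sodium enolate of 10 (NaH, DMF) with 1,3-dichlorobut-2-ene, a more reactive and non-polymerising electrophile, gives the C9 chlorobutenyl keto ester F3. Hydrolysis of its vinyl chloride (Hg(OAc)2, HCO2H, rt; the Wichterle sequence) unmasks the methyl ketone and gives 12.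

Step 3. Oxidative addition into the hindered tetrasubstituted vinyl triflate may be slow, and β-hydride elimination or protonation of the alkylzinc reagent may then consume the coupling partner. The fallback sets out from 4 and returns at 8, building the chain by enolate alkylation. Methoxycarbonylation of 4 (Pd(OAc)2, dppp, CO, MeOH, Et3N, DMF) gives the methyl cyclohexenecarboxylate F4. Reduction with i-Bu2AlH gives the allylic alcohol F5, and CBr4 with PPh3 gives the allylic bromide F6. Alkylation of the dianion of allyl acetoacetate (NaH, then n-BuLi, THF, 0 °C) at its terminal carbon with F6 gives 8 directly.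

**Further compounds**
F1 | step 5 | C10 tertiary alcohol: ethyl 3-[10α-hydroxy-2α-[(tert-butyldiphenylsilyl)oxy]-4,4,10-trimethylcyclohex-5-yl]propanoate (5α-H, labdane locants) | C[C@@]1(O)[C@@H](CCC(=O)OCC)C(C)(C)C[C@H](O[Si](c2ccccc2)(c2ccccc2)C(C)(C)C)C1
F2 | step 5 | hydroxy keto ester: allyl 5-[10α-hydroxy-2α-[(tert-butyldiphenylsilyl)oxy]-4,4,10-trimethylcyclohex-5-yl]-3-oxopentanoate (5α-H, labdane locants) | C[C@@]1(O)[C@@H](CCC(=O)CC(=O)OCC=C)C(C)(C)C[C@H](O[Si](c2ccccc2)(c2ccccc2)C(C)(C)C)C1
F3 | step 6 | C9 chlorobutenyl keto ester: allyl 2α-[(tert-butyldiphenylsilyl)oxy]-9α-(3-chlorobut-2-enyl)-4,4,10-trimethyl-8-oxo-trans-decalin-9β-carboxylate | O=C1CC[C@H]2C(C)(C)C[C@H](O[Si](c3ccccc3)(c3ccccc3)C(C)(C)C)C[C@]2(C)[C@@]1(CC=C(C)Cl)C(=O)OCC=C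
F4 | step 3 | methyl cyclohexenecarboxylate: methyl (4R)-4-[(tert-butyldiphenylsilyl)oxy]-2,6,6-trimethylcyclohex-1-ene-1-carboxylate | CC1=C(C(=O)OC)C(C)(C)C[C@H](O[Si](c2ccccc2)(c2ccccc2)C(C)(C)C)C1
F5 | step 3 | allylic alcohol: [(4R)-4-[(tert-butyldiphenylsilyl)oxy]-2,6,6-trimethylcyclohex-1-en-1-yl]methanol | CC1=C(CO)C(C)(C)C[C@H](O[Si](c2ccccc2)(c2ccccc2)C(C)(C)C)C1
F6 | step 3 | allylic bromide: (4R)-1-(bromomethyl)-4-[(tert-butyldiphenylsilyl)oxy]-2,6,6-trimethylcyclohex-1-ene | CC1=C(CBr)C(C)(C)C[C@H](O[Si](c2ccccc2)(c2ccccc2)C(C)(C)C)C1
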